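**Strategy.** Both CH2–C1 bonds joining the central catechol (ring B) to the outer rings A and C are cut. The feature exploited is that in each outer ring C1 sits para to the C4 oxygen and already carries bromine at C2 and C3. Each ring can therefore arrive dearomatised as a 2,3-dibromo p-quinone monoketal (C1 carbonyl, C4 ketal), an aryl cation equivalent. In one operation the methylenedioxy-masked ring B o-xylylene di-Grignard reagent adds to the carbonyl of two monoketal molecules, forming both benzylic C–C bonds. Reductive aromatisation, O-methylation, one symmetry-controlled bromination of ring B and global ether cleavage complete the target.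

Key step: step 7

Assumption: the target has no stereocentre; the two carbinol centres made in step 7 are formed without control and carried as a meso/dl mixture, because step 8 destroys both. Outer-ring atoms are numbered from the CH2-bearing carbon (C1) through the brominated carbons (C2, C3) to the oxygenated carbons (C4, C5).

**Step 1**
Reactants: 1 vanillin
Product: 3 2,3-dibromo-4-hydroxy-5-methoxybenzaldehyde (5,6-dibromovanillin), via 5-bromovanillin 2 (not isolated)
Conditions: Br2 (2.2 equiv), NaOAc, Fe powder (cat.), AcOH, rt
Reagents that add atoms: bromine, BrBr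
Why: Electrophilic aromatic bromination goes first ortho to the free phenol and then, with FeBr3 generated in situ, para to the methoxyl, the last open site being shielded between CHO and OMe.

**Step 2**
Reactants: 3 2,3-dibromo-4-hydroxy-5-methoxybenzaldehyde
Product: 4 2,3-dibromo-4,5-dimethoxybenzaldehyde
Conditions: MeI, K2CO3, DMF, rt
Reagents that add atoms: iodomethane, CI
Why: Williamson ether synthesis, in which the acidic bromine-flanked phenoxide is methylated under mild base without touching the aldehyde.

**Step 3**
Reactants: 4 2,3-dibromo-4,5-dimethoxybenzaldehyde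
Product: 6 2,3-dibromo-4,5-dimethoxyphenol, via aryl formate 5 (not isolated)
Conditions: mCPBA, CH2Cl2, 0 °C → rt; then K2CO3 (cat.), MeOH, rt
Reagents that add atoms: mCPBA, OOC(=O)c1cccc(Cl)c1
Why: Baeyer–Villiger oxidation, in which the aryl group (para methoxyl, ortho bromine) migrates in the Criegee adduct in preference to hydrogen, and the resulting formate is cleaved by base-catalysed methanolysis.

**Step 4**
Reactants: 6 2,3-dibromo-4,5-dimethoxyphenol
Product: 7 2,3-dibromo-4,4,5-trimethoxycyclohexa-2,5-dien-1-one (p-quinone monoketal)
Conditions: PhI(OAc)2, MeOH, 0 °C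
Reagents that add atoms: methanol, CO
Why: Oxidative dearomatisation of a p-methoxyphenol by the trivalent iodine reagent, with methanol trapping the activated ring at the methoxy-bearing para carbon, the standard entry to p-quinone monoketals.

**Step 5**
Reactants: 8 1,3-benzodioxole
Product: 10 5,6-bis(chloromethyl)-1,3-benzodioxole, via 5-(chloromethyl)-1,3-benzodioxole 9 (not isolated)
Conditions: (CH2O)n, conc. aq. HCl, HCl (g), 1,4-dioxane, 0 °C → rt
Reagents that add atoms: formaldehyde (as paraformaldehyde), C=O; hydrogen chloride, Cl
Why: Blanc chloromethylation occurs twice, each time para to one ring oxygen (C5, then C6), the positions ortho to oxygen being much less reactive.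

**Step 6**
Reactants: 10 5,6-bis(chloromethyl)-1,3-benzodioxole
Product: 11 [1,3-benzodioxole-5,6-diylbis(methylene)]bis(magnesium chloride)
Conditions: Mg powder (excess), THF, 20 °C, slow addition at high dilution; used at once
Reagents that add atoms: magnesium, [Mg]
Why: Grignard formation by insertion of magnesium into both benzylic C–Cl bonds under the chloride/THF/high-dilution regime known for o-xylylene dichloride, which suppresses Wurtz coupling and 1,4-elimination of the half-formed reagent.

**Step 7**
Reactants: 11 [1,3-benzodioxole-5,6-diylbis(methylene)]bis(magnesium chloride); 7 2,3-dibromo-4,4,5-trimethoxycyclohexa-2,5-dien-1-one (2.2 equiv)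
Product: 14 5,6-bis[(2,3-dibromo-1-hydroxy-4,4,5-trimethoxycyclohexa-2,5-dien-1-yl)methyl]-1,3-benzodioxole (bis(quinol ketal) adduct; meso/dl mixture), via mono-adduct chloromagnesium alkoxide 12 (not isolated), via bis(chloromagnesium alkoxide) 13 (not isolated)
Conditions: 11 added slowly to 7, THF, −78 → −40 °C; sat. aq. NH4Cl, −40 → 0 °C; crude product kept acid-free
Reagents that add atoms: none
Why: Each benzylic C–Mg bond adds as a carbon nucleophile to the magnesium-coordinated C1 carbonyl of one monoketal molecule, giving first alkoxide 12, which still carries one CH2MgCl arm, and then bis(alkoxide) 13, which is protonated on quench. The closest known reaction type is the 1,2-addition of Grignard and organolithium reagents to p-quinone monoketals and to vinylogous esters. No ring is closed. The two tertiary carbinol centres (C1 of each dienol) form without any controlling element, so a meso/dl mixture is expected, which is harmless because step 8 removes both centres. The step needs carbonyl attack in preference to conjugate addition–elimination and electron transfer: the C5 methoxyl makes C5=C6–C1=O a vinylogous ester with a deactivated β-carbon, the other β-carbon C3 is fully substituted and flanked by the quaternary ketal, and a hard benzylic Grignard reagent at −78 °C favours direct addition. Adding 11 to an excess of 7 keeps ketone in excess over carbanion, so that each arm is captured by its own monoketal molecule.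

**Step 8**
Reactants: 14 bis(quinol ketal) adduct
Product: 16 5,6-bis(2,3-dibromo-4-hydroxy-5-methoxybenzyl)-1,3-benzodioxole, via bis(quinol) 15 (not isolated)
Conditions: Zn dust, AcOH–H2O–THF, rt
Reagents that add atoms: water, O
Why: Aqueous acid hydrolyses each dimethyl ketal to the cross-conjugated dienone, which zinc reduces by two-electron transfer with loss of the C1 hydroxyl and rearomatisation (reductive aromatisation of p-quinols), erasing both stereocentres while the C–Br bonds, inert to Zn/AcOH at room temperature, survive.

**Step 9**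
Reactants: 16 5,6-bis(2,3-dibromo-4-hydroxy-5-methoxybenzyl)-1,3-benzodioxole
Product: 17 5,6-bis(2,3-dibromo-4,5-dimethoxybenzyl)-1,3-benzodioxole
Conditions: MeI, K2CO3, acetone, reflux
Reagents that add atoms: iodomethane, CI
Why: Williamson O-methylation removes the oxidisable free phenols before bromination and would also funnel any regioisomeric hydroxy-methoxy pattern from step 8 into the same dimethoxy rings.

**Step 10**
Reactants: 17 5,6-bis(2,3-dibromo-4,5-dimethoxybenzyl)-1,3-benzodioxole
Product: 18 4-bromo-5,6-bis(2,3-dibromo-4,5-dimethoxybenzyl)-1,3-benzodioxole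
Conditions: NBS (1.0 equiv), MeCN, 0 °C → rt, dark
Reagents that add atoms: N-bromosuccinimide, BrN1C(=O)CCC1=O
Why: Electrophilic aromatic bromination goes to the only electron-rich ring, the halogen-free dialkyl methylenedioxybenzene (ring B), whose two open positions are symmetry-equivalent, while each outer ring is deactivated by two bromines and the first bromine on ring B slows a second substitution.

**Step 11**
Reactants: 18 4-bromo-5,6-bis(2,3-dibromo-4,5-dimethoxybenzyl)-1,3-benzodioxole
Product: 19 3-bromo-4,5-bis(2,3-dibromo-4,5-dihydroxybenzyl)benzene-1,2-diol (target)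
Conditions: BBr3 (excess), CH2Cl2, −78 °C → rt; ice-water
Reagents that add atoms: none
Why: Lewis-acid ether cleavage, in which BBr3 coordinates each ether oxygen and bromide cleaves the four O–CH3 bonds and the O–CH2–O bridge, leaving aryl C–Br and diarylmethane bonds intact, and hydrolysis of the aryl borates releases the hexaphenol.

**Compound list**
1 | vanillin | COc1cc(C=O)ccc1O | starting material
2 | 5-bromovanillin (3-bromo-4-hydroxy-5-methoxybenzaldehyde) | COc1cc(C=O)cc(Br)c1O | intermediate (not isolated)
3 | 2,3-dibromo-4-hydroxy-5-methoxybenzaldehyde | COc1cc(C=O)c(Br)c(Br)c1O | intermediate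
4 | 2,3-dibromo-4,5-dimethoxybenzaldehyde | COc1cc(C=O)c(Br)c(Br)c1OC | intermediate
5 | 2,3-dibromo-4,5-dimethoxyphenyl formate | COc1cc(OC=O)c(Br)c(Br)c1OC | intermediate (not isolated)
6 | 2,3-dibromo-4,5-dimethoxyphenol | COc1cc(O)c(Br)c(Br)c1OC | intermediate
7 | 2,3-dibromo-4,4,5-trimethoxycyclohexa-2,5-dien-1-one | O=C1C=C(OC)C(OC)(OC)C(Br)=C1Br | intermediate
8 | 1,3-benzodioxole | c1ccc2OCOc2c1 | starting material
9 | 5-(chloromethyl)-1,3-benzodioxole | ClCc1ccc2OCOc2c1 | intermediate (not isolated)
10 | 5,6-bis(chloromethyl)-1,3-benzodioxole | ClCc1cc2OCOc2cc1CCl | intermediate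
11 | [1,3-benzodioxole-5,6-diylbis(methylene)]bis(magnesium chloride) | Cl[Mg]Cc1cc2OCOc2cc1C[Mg]Cl | intermediate
12 | mono-adduct, chloromagnesium alkoxide with one CH2MgCl arm (racemic, one enantiomer drawn) | Cl[Mg]O[C@]1(Cc2cc3OCOc3cc2C[Mg]Cl)C=C(OC)C(OC)(OC)C(Br)=C1Br | intermediate (not isolated)
13 | bis(chloromagnesium alkoxide) of 14 (meso/dl mixture, R,R drawn) | Cl[Mg]O[C@]1(Cc2cc3OCOc3cc2C[C@@]2(O[Mg]Cl)C=C(OC)C(OC)(OC)C(Br)=C2Br)C=C(OC)C(OC)(OC)C(Br)=C1Br | intermediate (not isolated)
14 | 5,6-bis[(2,3-dibromo-1-hydroxy-4,4,5-trimethoxycyclohexa-2,5-dien-1-yl)methyl]-1,3-benzodioxole (meso/dl mixture, R,R drawn) | O[C@]1(Cc2cc3OCOc3cc2C[C@@]2(O)C=C(OC)C(OC)(OC)C(Br)=C2Br)C=C(OC)C(OC)(OC)C(Br)=C1Br | intermediate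
15 | 5,6-bis[(2,3-dibromo-1-hydroxy-5-methoxy-4-oxocyclohexa-2,5-dien-1-yl)methyl]-1,3-benzodioxole (meso/dl mixture, R,R drawn) | O[C@]1(Cc2cc3OCOc3cc2C[C@@]2(O)C=C(OC)C(=O)C(Br)=C2Br)C=C(OC)C(=O)C(Br)=C1Br | intermediate (not isolated)
16 | 5,6-bis(2,3-dibromo-4-hydroxy-5-methoxybenzyl)-1,3-benzodioxole | COc1cc(Cc2cc3OCOc3cc2Cc2cc(OC)c(O)c(Br)c2Br)c(Br)c(Br)c1O | intermediate
17 | 5,6-bis(2,3-dibromo-4,5-dimethoxybenzyl)-1,3-benzodioxole | COc1cc(Cc2cc3OCOc3cc2Cc2cc(OC)c(OC)c(Br)c2Br)c(Br)c(Br)c1OC | intermediate
18 | 4-bromo-5,6-bis(2,3-dibromo-4,5-dimethoxybenzyl)-1,3-benzodioxole | COc1cc(Cc2cc3OCOc3c(Br)c2Cc2cc(OC)c(OC)c(Br)c2Br)c(Br)c(Br)c1OC | intermediate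
19 | 3-bromo-4,5-bis(2,3-dibromo-4,5-dihydroxybenzyl)benzene-1,2-diol (achiral) | Oc1cc(Cc2cc(O)c(O)c(Br)c2Cc2cc(O)c(O)c(Br)c2Br)c(Br)c(Br)c1O | target

**Step count**
Total: 11 steps. Longest linear sequence: 9 steps (vanillin: steps 1–4, then 7–11).

**Steps most likely to fail**

Step 7. What may go wrong: electron transfer from the benzylic Grignard reagent to the easily reduced dienone (returning the phenol and coupling the benzylic arms), conjugate addition with loss of bromide or methoxide, or addition that stops after one arm. The fallback replaces carbanion addition by Friedel–Crafts benzylation. It sets out from 4, which is reduced with NaBH4 in MeOH to (2,3-dibromo-4,5-dimethoxyphenyl)methanol F1. Two equivalents of F1 then alkylate 1,3-benzodioxole 8 under BF3·OEt2 in CH2Cl2 (0 °C → rt), first para to one ring oxygen to give 5-(2,3-dibromo-4,5-dimethoxybenzyl)-1,3-benzodioxole F2 and then para to the other. This delivers 17, where the route is rejoined before step 10.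

Step 6. What may go wrong: Wurtz-type coupling, or 1,4-elimination of the half-magnesiated chloride to an o-quinodimethane that oligomerises, so that little titratable di-Grignard reagent forms. The fallback replaces direct insertion by tin–lithium exchange and transmetalation. It sets out from 10, which is treated with Bu3SnLi in THF at −78 °C to give 5,6-bis[(tributylstannyl)methyl]-1,3-benzodioxole F3. n-BuLi (2 equiv, THF, −78 °C) exchanges both tin groups to give 5,6-bis(lithiomethyl)-1,3-benzodioxole F4, and MgCl2 converts this into 11, which is used directly in step 7.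

Step 8. What may go wrong: acid ionisation of the tertiary allylic carbinol before the ketal is hydrolysed (allylic transposition or alkyl shift), or reductive loss of the bromine next to the carbonyl during electron transfer. The fallback replaces the dissolving metal by hydride reduction and dehydration. It sets out from 14, which is hydrolysed with dilute aqueous oxalic acid in THF to the bis(quinol) 15, isolated this time. NaBH4 with CeCl3·7H2O in MeOH at −78 °C reduces both carbonyl groups to 5,6-bis[(2,3-dibromo-1,4-dihydroxy-5-methoxycyclohexa-2,5-dien-1-yl)methyl]-1,3-benzodioxole F5. Catalytic TsOH in CH2Cl2 then removes the tertiary hydroxyl and the C4 hydrogen of each ring as water (dehydrative aromatisation), giving 16 and rejoining the route at step 9.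

**Further compounds**
F1 | step 7 | (2,3-dibromo-4,5-dimethoxyphenyl)methanol | COc1cc(CO)c(Br)c(Br)c1OC
F2 | step 7 | 5-(2,3-dibromo-4,5-dimethoxybenzyl)-1,3-benzodioxole | COc1cc(Cc2ccc3OCOc3c2)c(Br)c(Br)c1OC
F3 | step 6 | 5,6-bis[(tributylstannyl)methyl]-1,3-benzodioxole | CCCC[Sn](CCCC)(CCCC)Cc1cc2OCOc2cc1C[Sn](CCCC)(CCCC)CCCC
F4 | step 6 | 5,6-bis(lithiomethyl)-1,3-benzodioxole | [Li]Cc1cc2OCOc2cc1C[Li]
F5 | step 8 | 5,6-bis[(2,3-dibromo-1,4-dihydroxy-5-methoxycyclohexa-2,5-dien-1-yl)methyl]-1,3-benzodioxole (diastereomer mixture; carbinol centres drawn as in 14, CH(OH) centres undefined) | O[C@]1(Cc2cc3OCOc3cc2C[C@@]2(O)C=C(OC)C(O)C(Br)=C2Br)C=C(OC)C(O)C(Br)=C1Br
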